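**Plan**
- Retrosynthesis first cuts the O–S bond of the 7-sulfate, then opens ring C at three bonds, C4a–C4, C4–C3 and O1–C2. This gives a 2-iodoresorcinol (ring A), carbon monoxide (C4) and an arylacetylene (C2, C3 and ring B).
- The enabling feature is that C4 is an isolated carbonyl carbon between C4a and C3, and that C4a lies between two oxygen-bearing carbons (C5 and C8a) which are equivalent in the iodide. Either hydroxyl can become O1, and the other is left as the chelated 5-OH.
- Forward, ring A comes from phloroglucinol (silylated at the future O7, iodinated at the future C4a) and ring B from benzyl-protected protocatechualdehyde via its alkyne. Ring C is the only ring formed, in one palladium-catalysed carbonylative annulation.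
- The end game frees the 7-OH with fluoride, sulfates it while the 5-OH is chelated and ring B is benzylated, then removes the benzyl ethers and exchanges the counter-ion for a proton.
- The target has no stereocentre and none is created. Only regiochemistry needs control: site of iodination, flavone against aurone closure, and site of sulfation.

Key step: step 4

Assumption: the target is taken as drawn, as the free hydrogen sulfate and not a salt, so the last operation exchanges the ammonium counter-ion for a proton.

**Route**

Step 1
Reactants: 1 phloroglucinol (benzene-1,3,5-triol)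
Product: 2 5-(triisopropylsilyloxy)benzene-1,3-diol
Conditions: iPr3SiCl (1 equiv), imidazole, 1 (3 equiv), DMF, 0 °C to rt
Reagents that add atoms: chlorotriisopropylsilane, CC(C)[Si](Cl)(C(C)C)C(C)C
Why: Imidazole-promoted O-silylation of a phenol; with the cheap triol in excess the mono-ether should predominate statistically, unchanged 1 is washed into water and the less polar bis-ether is removed by chromatography.

Step 2
Reactants: 2 5-(triisopropylsilyloxy)benzene-1,3-diol
Product: 3 2-iodo-5-(triisopropylsilyloxy)benzene-1,3-diol
Conditions: I2 (1.0 equiv), NaHCO3, THF–H2O, 0 °C; Na2S2O3 quench, no acid in the work-up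
Reagents that add atoms: iodine, II
Why: Electrophilic aromatic iodination of the resorcinol phenoxide under iodine–bicarbonate conditions, which are known to place iodine between the two hydroxyls of resorcinols; that carbon is also para to the silyloxy group, and the two alternative positions are screened by the triisopropylsilyl group.

Step 3
Reactants: 4 3,4-bis(benzyloxy)benzaldehyde
Product: 5 1,2-bis(benzyloxy)-4-ethynylbenzene
Conditions: dimethyl (1-diazo-2-oxopropyl)phosphonate, K2CO3, MeOH–THF, rt
Reagents that add atoms: dimethyl (1-diazo-2-oxopropyl)phosphonate, CC(=O)C(=[N+]=[N-])P(=O)(OC)OC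
Why: Seyferth–Gilbert homologation in its Ohira–Bestmann form: methanolysis of the reagent releases the diazomethylphosphonate anion, which adds to the non-enolisable aldehyde, and loss of dimethyl phosphate and N2 with a 1,2-hydrogen shift gives the terminal alkyne while the benzyl ethers are inert to K2CO3/MeOH.

Step 4
Reactants: 3 2-iodo-5-(triisopropylsilyloxy)benzene-1,3-diol; 5 1,2-bis(benzyloxy)-4-ethynylbenzene; 6 carbon monoxide
Product: 9 3',4'-bis(benzyloxy)-5-hydroxy-7-(triisopropylsilyloxy)flavone, via ynone 7 (not isolated), via enaminone 8 (not isolated)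
Conditions: PdCl2(PPh3)2 (5 mol %), CO (5 bar), Et2NH (excess), DMF, 60 °C, no copper salt
Reagents that add atoms: none
Why: The divalent palladium of PdCl2(PPh3)2 is reduced in the flask to zerovalent palladium, which inserts into the C–I bond at the future C4a; CO insertion gives an aroyl–palladium species, and amine-assisted alkynylation with 5 followed by reductive elimination forms C4a–C4 and C4–C3 in ynone 7. Diethylamine then adds to the ynone to give enaminone 8, and one of the two ortho hydroxyls attacks the amine-bearing carbon in a 6-endo-trig addition–elimination (formally 6-endo-dig on the ynone) that forms O1–C2, closes ring C and returns Et2NH. The closest known reaction type is the palladium-catalysed carbonylative coupling–cyclisation of ortho-iodophenols with terminal arylacetylenes to flavones. No stereocentre is formed. CO insertion must precede alkynylation, which is secured by the CO pressure, the absence of copper and the doubly ortho-substituted aryl–palladium species that is relieved by migration to CO; six- rather than five-membered closure (flavone, not aurone) is secured by the secondary amine, because in 8 only the future C2 is electrophilic. The mirror symmetry of 3 makes the two hydroxyls equivalent, so no choice arises, the unused one ends as the chelated 5-OH, and the silyl ether, meta to both, cannot migrate.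

Step 5
Reactants: 9 3',4'-bis(benzyloxy)-5-hydroxy-7-(triisopropylsilyloxy)flavone
Product: 10 3',4'-bis(benzyloxy)-5,7-dihydroxyflavone
Conditions: Bu4NF, AcOH, THF, 0 °C
Reagents that add atoms: none
Why: Fluoride-induced cleavage of an aryl silyl ether, fast here because the 7-phenoxide of a flavone is a good leaving group on silicon; the AcOH buffer keeps the medium near neutral so that the pyranone ring and the benzyl ethers are untouched.

Step 6
Reactants: 10 3',4'-bis(benzyloxy)-5,7-dihydroxyflavone
Product: 11 triethylammonium 3',4'-bis(benzyloxy)-5-hydroxyflavon-7-yl sulfate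
Conditions: SO3·NEt3, Et3N, DMF, rt to 40 °C; chromatography on Et3N-doped silica
Reagents that add atoms: sulfur trioxide–triethylamine complex, CC[N+](CC)(CC)S(=O)(=O)[O-]
Why: O-Sulfonation of a phenol by an amine–SO3 complex: the 7-OH is the only hydroxyl that is neither benzylated nor held in the hydrogen bond to the C4 carbonyl, and the complex supplies both the SO3 unit and the counter-ion, so the reaction is a plain addition.

Step 7
Reactants: 11 triethylammonium 3',4'-bis(benzyloxy)-5-hydroxyflavon-7-yl sulfate
Product: 13 luteolin 7-sulfate (3',4',5-trihydroxyflavon-7-yl hydrogen sulfate), via triethylammonium luteolin 7-sulfate 12 (not isolated)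
Conditions: H2 (1 atm), 10% Pd/C, MeOH–THF, rt; filter; sulfonated polystyrene resin (H+ form), H2O–MeOH, 0 °C; freeze-dry
Reagents that add atoms: none
Why: Catalytic hydrogenolysis of the two benzyl ethers, under which the aryl sulfate anion and the cross-conjugated pyranone double bond should persist at atmospheric pressure, followed by exchange of triethylammonium for a proton on the acidic resin in the cold and freeze-drying to limit acid-catalysed solvolysis of the sulfate.

**Compound list**
1 | phloroglucinol (benzene-1,3,5-triol) | Oc1cc(O)cc(O)c1 | starting material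
2 | 5-(triisopropylsilyloxy)benzene-1,3-diol | Oc1cc(O)cc(O[Si](C(C)C)(C(C)C)C(C)C)c1 | intermediate
3 | 2-iodo-5-(triisopropylsilyloxy)benzene-1,3-diol | Oc1cc(O[Si](C(C)C)(C(C)C)C(C)C)cc(O)c1I | intermediate
4 | 3,4-bis(benzyloxy)benzaldehyde | O=Cc1ccc(OCc2ccccc2)c(OCc2ccccc2)c1 | starting material
5 | 1,2-bis(benzyloxy)-4-ethynylbenzene | C#Cc1ccc(OCc2ccccc2)c(OCc2ccccc2)c1 | intermediate
6 | carbon monoxide | [C-]#[O+] | starting material
7 | 3-[3,4-bis(benzyloxy)phenyl]-1-[2,6-dihydroxy-4-(triisopropylsilyloxy)phenyl]prop-2-yn-1-one | O=C(C#Cc1ccc(OCc2ccccc2)c(OCc2ccccc2)c1)c1c(O)cc(O[Si](C(C)C)(C(C)C)C(C)C)cc1O | intermediate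
8 | (E)-3-[3,4-bis(benzyloxy)phenyl]-3-(diethylamino)-1-[2,6-dihydroxy-4-(triisopropylsilyloxy)phenyl]prop-2-en-1-one | O=C(/C=C(/N(CC)CC)c1ccc(OCc2ccccc2)c(OCc2ccccc2)c1)c1c(O)cc(O[Si](C(C)C)(C(C)C)C(C)C)cc1O | intermediate
9 | 3',4'-bis(benzyloxy)-5-hydroxy-7-(triisopropylsilyloxy)flavone | O=c1cc(-c2ccc(OCc3ccccc3)c(OCc3ccccc3)c2)oc2cc(O[Si](C(C)C)(C(C)C)C(C)C)cc(O)c12 | intermediate
10 | 3',4'-bis(benzyloxy)-5,7-dihydroxyflavone | O=c1cc(-c2ccc(OCc3ccccc3)c(OCc3ccccc3)c2)oc2cc(O)cc(O)c12 | intermediate
11 | triethylammonium 3',4'-bis(benzyloxy)-5-hydroxyflavon-7-yl sulfate | O=c1cc(-c2ccc(OCc3ccccc3)c(OCc3ccccc3)c2)oc2cc(OS(=O)(=O)[O-])cc(O)c12.CC[NH+](CC)CC | intermediate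
12 | triethylammonium luteolin 7-sulfate | O=c1cc(-c2ccc(O)c(O)c2)oc2cc(OS(=O)(=O)[O-])cc(O)c12.CC[NH+](CC)CC | intermediate
13 | luteolin 7-sulfate (3',4',5-trihydroxyflavon-7-yl hydrogen sulfate) | O=c1cc(-c2ccc(O)c(O)c2)oc2cc(OS(=O)(=O)O)cc(O)c12 | target

**Step count**
Total: 7 steps. Longest linear sequence: 6 steps (steps 1, 2, 4, 5, 6, 7); step 3 is the side branch to the alkyne.

**Steps most likely to fail**

Step 4. Three processes could compete with the annulation:
- alkynylation of the aryl–palladium species before CO insertion, followed by 5-endo closure to a 2-arylbenzofuran;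
- 5-exo closure of the ynone to the aurone;
- reductive loss of iodine from the electron-rich, doubly ortho-substituted iodide.

Partial loss of the silyl group under the amine would be harmless, since it leads to 10. The fallback masks the phenols and separates the events. Setting out from 3, Ac2O in pyridine should give 2-iodo-5-(triisopropylsilyloxy)-1,3-phenylene diacetate F1. The ring of F1 is less electron-rich and no phenol can cyclise. A carbonylative Sonogashira coupling of F1 with 5 and 6 (PdCl2(PPh3)2, Et3N, CO, THF) should then give the isolable ynone 2-{3-[3,4-bis(benzyloxy)phenyl]prop-2-ynoyl}-5-(triisopropylsilyloxy)-1,3-phenylene diacetate F2. Treatment of F2 with Et2NH in EtOH should cleave both aryl acetates by aminolysis, form the enaminone and close ring C, returning to the route at 9.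

Step 2. Iodine may attack beside the silyloxy group or twice on the ring, and the iodide may lose iodine by ipso-protonation during work-up. The fallback reverses the order of the two operations so that symmetry decides the site. Setting out from 1, I2/NaHCO3 in water at 0 °C should give 2-iodobenzene-1,3,5-triol F3, since all three ring CH positions of 1 are equivalent. iPr3SiCl/imidazole should then silylate the hydroxyl remote from iodine in preference to the two hindered ones flanking it. This returns to the route at 3 and replaces steps 1 and 2.

Step 6. O-Sulfonation of the weakly nucleophilic 7-phenoxide (a vinylogous carboxylate) may stall, and the ammonium salt may lose its sulfate on silica. The fallback carries the sulfate as a neutral, masked diester.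
- Setting out from 10, 2,2,2-trichloroethyl chlorosulfate with Et3N and DMAP in THF should give 3',4'-bis(benzyloxy)-5-hydroxyflavon-7-yl 2,2,2-trichloroethyl sulfate F4, which can be purified as an ordinary neutral compound.
- Zn dust and HCO2NH4 in MeOH should then remove the trichloroethyl group by reductive fragmentation, giving ammonium 3',4'-bis(benzyloxy)-5-hydroxyflavon-7-yl sulfate F5.
- Hydrogenolysis over Pd/C should give ammonium luteolin 7-sulfate F6, and the acidic resin used in step 7 should release the free acid, rejoining the route at 13.

**Further compounds**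
F1 | step 4 | 2-iodo-5-(triisopropylsilyloxy)-1,3-phenylene diacetate | CC(=O)Oc1cc(O[Si](C(C)C)(C(C)C)C(C)C)cc(OC(C)=O)c1I
F2 | step 4 | 2-{3-[3,4-bis(benzyloxy)phenyl]prop-2-ynoyl}-5-(triisopropylsilyloxy)-1,3-phenylene diacetate | CC(=O)Oc1cc(O[Si](C(C)C)(C(C)C)C(C)C)cc(OC(C)=O)c1C(=O)C#Cc1ccc(OCc2ccccc2)c(OCc2ccccc2)c1
F3 | step 2 | 2-iodobenzene-1,3,5-triol | Oc1cc(O)c(I)c(O)c1
F4 | step 6 | 3',4'-bis(benzyloxy)-5-hydroxyflavon-7-yl 2,2,2-trichloroethyl sulfate | O=c1cc(-c2ccc(OCc3ccccc3)c(OCc3ccccc3)c2)oc2cc(OS(=O)(=O)OCC(Cl)(Cl)Cl)cc(O)c12
F5 | step 6 | ammonium 3',4'-bis(benzyloxy)-5-hydroxyflavon-7-yl sulfate | O=c1cc(-c2ccc(OCc3ccccc3)c(OCc3ccccc3)c2)oc2cc(OS(=O)(=O)[O-])cc(O)c12.[NH4+]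
F6 | step 6 | ammonium luteolin 7-sulfate | O=c1cc(-c2ccc(O)c(O)c2)oc2cc(OS(=O)(=O)[O-])cc(O)c12.[NH4+]
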